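## Structural features

The target is a trans-decalin (ring A = C1–C5/C10, ring B = C5–C10) whose C11 carries the 7-oxygen of a coumarin as an alkyl aryl ether. Labdane numbering is used for all compounds: C11 on C9, exocyclic C17 on C8, C18 methyl and C19 CH2O on C4, C20 methyl on C10. Five stereocentres form the unbroken chain C3–C4–C5–C10–C9 (3R,4R,5S,9R,10R). C4 and C10 are quaternary, their C19 and C20 substituents are syn-diaxial on one face, and the C3 hydroxyl and the C9 arm are equatorial. The C20/H5 pair is antipodal to that of the common drimanes, so the customary drimane chiral pool would give the wrong enantiomer, and it has no oxygen at C3 or C19. The fragile points are these: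
- the primary acetate, 1,3 to a free secondary hydroxyl (migration, solvolysis);
- the exocyclic C8=C17 bond (acid moves it into the ring);
- H9, which is allylic and β to the aryloxy group (elimination);
- the coumarin lactone (aqueous base).

The ether bond is not the problem. The real difficulty is the oxygenated axial C19 on quaternary C4 next to C3–OH, correct relative to C5, C10 and C9, in the ent series, with the alkene held exocyclic.

The key step exploits the fact that C11 is the only atom through which rings A/B are joined to the rest of the molecule. The whole set C1–C11, C17–C20, O3 and O19, with all five configurations and C8=C17, is the decalin half of the cheap ent-labdane lactone andrographolide (1), where C11 is bound to a C5 lactone unit (C12–C16).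

The route in one sentence: site-selective oxidative scission of the C11=C12 bond of the C20 dienyl butenolide 3, which discards C12–C16 and leaves the complete C15 core with C11 as an aldehyde.

## Logic of the disconnections

**8 ⇒ 6 + 7.** The C11–O(aryl) bond is cut on its alkyl side. It is the only bond between the two halves, and C11 is not stereogenic. The cut keeps the flat, base-sensitive lactone out of all oxidative chemistry. The problem shrinks from C26 to a C17 core plus a commodity phenol. The forward step must substitute a β-branched primary carbon under near-neutral conditions. It must leave the C3 hydroxyl and the acetate alone and must not eliminate towards C9.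

**6 ⇒ 5.** No skeletal bond is cut. C11 is raised to the aldehyde level so that it can be the stump of a cleaved alkene. The forward reduction must be fast and cold, because in 5 H9 is both allylic and α to the carbonyl group.

**5 ⇒ 3 (through 4).** This is the key disconnection, read backwards as a reconnection. The C11 carbonyl carbon is joined through an E C11=C12 double bond to a C5 butenolide (C12–C16). Forwards, both bonds between C11 and C12 are cut.
- 3 is larger than 5 by five carbons, but it lies two functional-group operations from 1.
- 1 already holds rings A and B, both quaternary carbons, all five stereocentres in the required ent series, O3, O19 and C8=C17.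
- No ring and no stereocentre has to be made, so the hardest group of stereocentres is settled in this one operation.
- The demand is site selectivity: one alkene out of three must be cleaved, and the new β,γ-unsaturated aldehyde must keep C9 and the exocyclic alkene as they are.

**3 ⇒ 2.** The acetyl–O19 bond is cut. The acetylation is placed before the key step because 2 has only two hydroxyl groups, one primary and one hindered secondary. After it, C11–OH is the only primary hydroxyl that ever appears, so no protecting group is needed. The demand is primary-over-secondary selectivity with about one equivalent of acylating agent.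

**2 ⇒ 1.** This is a retro-1,4-elimination. Water is added back across C11–H and C14–O, which restores the C12=C13 alkylidene lactone. In 1 the side-chain alkene lies one carbon too far from the ring and is electron-poor. The forward transposition brings the scissile π bond exactly to C11 and makes it a diene terminus. The demand is γ-deprotonation at C11 only, E geometry, and no disturbance of C9.

## Other disconnections considered

**Alternative 1:** (the first that comes to mind) cut C4–C5 and C9–C10. The forward key step is the biomimetic bicyclisation of the open-chain epoxy-farnesyl umbelliferyl ether A1, triggered by Ti(III) (radical) or by a Lewis acid (cationic), which would lead directly to 8.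
- Chair–chair folding puts the oxirane substituent that is cis to the chain into the axial position, so A1 needs the Z-CH2OAc group and a single oxirane configuration.
- Terminal allylic oxidation of a farnesyl chain is E-selective. The Z-allylic alcohol would therefore have to be built by chain degradation and Z-selective olefination before an asymmetric epoxidation, on a triene with three similar alkenes.
- In the radical mode C4 becomes a planar β-acyloxy radical. Its oxirane information is lost by rotation about C3–C4, and a 1,2-acyloxy shift or β-elimination can compete.
- In the cationic mode the acetoxymethyl group destabilises the developing C4 cation and the acetate carbonyl can capture it. The terminating proton loss also does not distinguish C17 from C7 or C9.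
- The chosen plan takes C4 and the other four centres ready-made and is shorter.

**Alternative 2:** cut C1–C10 and C4–C5 (Robinson annulation logic). The forward key step is the D-proline-catalysed intramolecular aldol condensation (Hajos–Parrish–Eder–Sauer–Wiechert type) that gives the (R)-Wieland–Miescher ketone A2.
- A2 fixes C10 only.
- C18, C19, C11 and C17 would each need a C–C bond formation of its own.
- C4 requires the oxygenated carbon first and methyl last, because the second electrophile enters the C3 enolate anti to C20 and ends equatorial.
- C5 needs a dissolving-metal reduction and C3 a hydride reduction.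
- C9 needs a homologation of a hindered ketone next to C10, and C8 needs an oxidation-level adjustment before methylenation.
- Four of the five stereocentres would be set one at a time, over well more than a dozen operations with several protecting groups.

**Alternative 3:** keep 1 as the source but cut where its own alkene lies, C12=C13, and then cut C11–C12 in a decarboxylative C(sp3)–O coupling. The sequence would be oxidative cleavage and oxidation to the C12 acid A3, activation as the N-hydroxyphthalimide ester A4, and copper/photoredox coupling of the C11 radical with 7. The ether would form in the same operation that removes C12, which is attractive.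
- Two scissions are needed instead of one.
- The first must oxidise an electron-poor alkylidene lactone in the presence of the more nucleophilic C8=C17, against the substrate's bias.
- The primary C11 radical is homoallylic to C8=C17. A 3-exo closure, followed by reopening to the more stable secondary C9 radical (expansion of ring B), competes with capture by copper.
- The count of steps is also higher.

Key step: step 3

Assumption: commercial andrographolide is the natural enantiomer, with decalin centres 3R,4R,5S,9R,10S. The change of the C10 descriptor to R in 2–8 reflects only a change of substituent priority at C9/C5, not of geometry.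

## Steps

Step 1
Reactants: 1 andrographolide
Product: 2 14-deoxy-11,12-didehydroandrographolide (E-C11=C12, C13=C14 butenolide; free 3-OH and 19-OH)
Conditions: neutral Al2O3, pyridine, reflux
Reagents that add atoms: none
Why: Vinylogous E1cB (1,4-)dehydration, a known conversion in this series: the γ-hydrogen at C11 of the α-alkylidene lactone is removed, the dienolate expels the alumina-activated C14 hydroxyl, and the π bonds shift to the E-dienyl butenolide. Only the C14 stereocentre, which is not needed, is destroyed; C3, C4, C5, C9 and C10 are untouched.

Step 2
Reactants: 2 14-deoxy-11,12-didehydroandrographolide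
Product: 3 19-O-acetyl-14-deoxy-11,12-didehydroandrographolide
Conditions: Ac2O (1.05 equiv), pyridine, CH2Cl2, 0 °C
Reagents that add atoms: acetic anhydride, CC(=O)OC(C)=O
Why: Kinetically regioselective O-acylation: the primary C19–OH should react ahead of the equatorial secondary C3–OH, which is flanked by quaternary C4. One equivalent at low temperature without a nucleophilic catalyst keeps the second acylation slow; no stereocentre is involved.

Step 3
Reactants: 3 19-O-acetyl-14-deoxy-11,12-didehydroandrographolide
Product: 5 (3R,4R,5S,9R,10R)-19-acetoxy-3-hydroxy-12,13,14,15,16-pentanorlabd-8(17)-en-11-al, via 11,12-diol 4 (not isolated)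
Conditions: OsO4 (2 mol %), NaIO4 (2.1 equiv), 2,6-lutidine (2 equiv), 1,4-dioxane–H2O (3:1), 0 °C to rt
Reagents that add atoms: osmium tetroxide, O=[Os](=O)(=O)=O (delivers the oxygen to C11); sodium periodate, [Na+].[O-]I(=O)(=O)=O (terminal oxidant that supplies this oxygen)
Why: Lemieux–Johnson oxidation, i.e. osmium-catalysed syn-dihydroxylation followed in situ by Malaprade glycol cleavage. OsO4 adds by [3+2] cycloaddition across C11=C12, the osmate(VI) ester is hydrolysed to diol 4 while periodate returns Os(VI) to Os(VIII), and the cyclic periodate ester of 4 fragments into aldehyde 5 and a water-soluble C5 formylbutenolide. The step closes no ring and leaves no new stereocentre (the two carbinol centres of 4 are transient, so their configuration is irrelevant); its stereochemical role is to release C3, C4, C5, C9 and C10 of the natural product unchanged in a C15 frame. One of three alkenes must react: C13=C14 is trisubstituted and directly conjugated to the lactone carbonyl and is therefore deactivated towards the electrophilic oxidant; C8=C17 is screened on one face by the syn-axial C20 methyl, and attack on its other face would force C17 into that same 1,3-diaxial position, so both modes are penalised; C11=C12 is an E-1,2-disubstituted diene terminus that projects equatorially away from the decalin and has the highest-lying π level. Periodate is held near the two equivalents that the equation demands, so that no oxidant remains once the UV-active diene is consumed. 2,6-Lutidine buffers the medium, speeds osmate hydrolysis and suppresses both the shift of C8=C17 into conjugation and enolisation at C9, where the equatorial formyl group is in any case the more stable epimer. The free C3–OH and the acetate are inert, since O3 and O19 are 1,3-related and no other vicinal diol is present.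

Step 4
Reactants: 5 (3R,4R,5S,9R,10R)-19-acetoxy-3-hydroxy-12,13,14,15,16-pentanorlabd-8(17)-en-11-al
Product: 6 (3R,4R,5S,9R,10R)-19-acetoxy-12,13,14,15,16-pentanorlabd-8(17)-ene-3,11-diol
Conditions: NaBH4, MeOH–CH2Cl2 (1:1), −20 °C, short time; aq NH4Cl
Reagents that add atoms: none
Why: 1,2-Hydride reduction of an aldehyde, much faster than attack on the hindered neopentyl acetate. The low temperature and the immediate mildly acidic quench leave no time for enolisation at C9, alkene migration or acetyl transfer; C11 is not stereogenic.

Step 5
Reactants: 6 (3R,4R,5S,9R,10R)-19-acetoxy-12,13,14,15,16-pentanorlabd-8(17)-ene-3,11-diol; 7 umbelliferone (7-hydroxycoumarin)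
Product: 8 target, 7-{[(3R,4R,5S,9R,10R)-19-acetoxy-3-hydroxy-12,13,14,15,16-pentanorlabd-8(17)-en-11-yl]oxy}coumarin
Conditions: PPh3, DIAD, THF, 0 °C to rt
Reagents that add atoms: none
Why: Mitsunobu etherification: the acidic phenol 7 (pKa near 8) protonates the betaine, and its phenoxide displaces the alkoxyphosphonium group at primary C11 under essentially neutral conditions that spare the acetate, the lactone and the alkene. The C3–OH is a secondary neopentyl-type equatorial alcohol whose backside is blocked by C4 and the ring, so it should not be substituted; no stereocentre changes.

## Compound list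

1 | andrographolide | C=C1CC[C@@H]2[C@](C)(CO)[C@H](O)CC[C@@]2(C)[C@@H]1C/C=C3/C(=O)OC[C@H]3O | starting material
2 | 14-deoxy-11,12-didehydroandrographolide | C=C1CC[C@@H]2[C@](C)(CO)[C@H](O)CC[C@@]2(C)[C@@H]1/C=C/C3=CCOC3=O | intermediate
3 | 19-O-acetyl-14-deoxy-11,12-didehydroandrographolide | C=C1CC[C@@H]2[C@](C)(COC(C)=O)[C@H](O)CC[C@@]2(C)[C@@H]1/C=C/C3=CCOC3=O | intermediate
4 | 11,12-diol of 3 (syn addition, both facial isomers, C11/C12 left undefined because both centres are destroyed) | C=C1CC[C@@H]2[C@](C)(COC(C)=O)[C@H](O)CC[C@@]2(C)[C@@H]1C(O)C(O)C3=CCOC3=O | intermediate
5 | (3R,4R,5S,9R,10R)-19-acetoxy-3-hydroxy-12,13,14,15,16-pentanorlabd-8(17)-en-11-al | C=C1CC[C@@H]2[C@](C)(COC(C)=O)[C@H](O)CC[C@@]2(C)[C@@H]1C=O | intermediate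
6 | (3R,4R,5S,9R,10R)-19-acetoxy-12,13,14,15,16-pentanorlabd-8(17)-ene-3,11-diol | C=C1CC[C@@H]2[C@](C)(COC(C)=O)[C@H](O)CC[C@@]2(C)[C@@H]1CO | intermediate
7 | umbelliferone (7-hydroxy-2H-chromen-2-one) | Oc1ccc2ccc(=O)oc2c1 | starting material
8 | CNP0271943.1 | C=C1CC[C@@H]2[C@](C)(COC(C)=O)[C@H](O)CC[C@@]2(C)[C@@H]1COc1ccc2ccc(=O)oc2c1 | target

## Step count and least certain steps

Total step count: 5. Longest linear sequence: 5 (1 → 8); 7 is purchased.

**Step 3 (key step).** The most likely failure is insufficient site selectivity. Osmylation of C8=C17 could compete with that of C11=C12, because the electronic advantage of a cross-conjugated diene terminus over a 1,1-dialkyl alkene is modest and the discrimination rests mainly on sterics. A second failure mode is migration of C8=C17 into conjugation with the new aldehyde during work-up. The fallback removes the competition instead of relying on it and sets out from 3.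
- Buffered mCPBA (NaHCO3, CH2Cl2, 0 °C) is electrophilic and should pick the only alkene not tied to an acceptor, on the face opposite to C20. This gives the (8S)-8,17-epoxide F1.
- Exhaustive ozonolysis (O3, CH2Cl2–MeOH, −78 °C; Me2S) then needs no selectivity and gives the epoxy aldehyde F2.
- F2 is reduced in the same flask with NaBH4 to the epoxy alcohol F3.
- A Cornforth-type reductive deoxygenation (NaI, Zn, NaOAc/AcOH) opens the oxirane at primary C17 to the iodohydrin F4. Zinc-induced 1,2-elimination restores C8=C17 regiospecifically, and the route is rejoined at 6.

**Step 5.** The most likely failure is slow substitution at the β-branched C11. The alkoxyphosphonium ion could then decay by E2 loss of the allylic H9, be intercepted by the hydrazide, or allow some activation of C3–OH. The fallback forms the other C–O bond, so that no substitution at C11 is needed. It sets out from 6. A Buchwald–Hartwig-type palladium-catalysed C–O coupling joins the primary alcohol to purchased 7-bromocoumarin F5 (bulky biaryl phosphine such as RockPhos, Cs2CO3, toluene, 80–90 °C). The primary hydroxyl should couple in preference to the hindered secondary one, and the route is rejoined at 8.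

**Step 2.** The most likely failure is poor discrimination between the two hydroxyls, with over-acetylation, because C19–OH is primary but neopentyl and axial. The fallback replaces kinetic discrimination by directed activation and sets out from 2. Bu2SnO (toluene, reflux, water removed) gives the six-membered 3,19-O-dibutylstannylene acetal F6. Acylation of F6 with AcCl at 0 °C is expected at the primary oxygen, and aqueous work-up rejoins the route at 3.

**Step 4.** The most likely failure is acetyl transfer from O19 to O3 or methanolysis under the alkoxide/borate conditions, together with enolisation of 5 before hydride delivery. The fallback postpones the acetate and sets out from 2.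
- 2,2-Dimethoxypropane/PPTS gives the 3,19-acetonide F7.
- The same osmium/periodate scission runs through the acetonide 11,12-diol F8 to the acetonide aldehyde F9.
- NaBH4 gives the acetonide alcohol F10.
- Mitsunobu reaction with 7 gives the acetonide ether F11.
- AcOH–H2O (7:3, rt) liberates the 3,19-diol ether F12.
- Ac2O/pyridine at 0 °C acetylates the primary C19–OH, and the route is rejoined at 8.

## Further compounds

F1 | step 3 | (8S)-8,17-epoxide of 3 | O1C[C@@]12CC[C@@H]3[C@](C)(COC(C)=O)[C@H](O)CC[C@@]3(C)[C@@H]2/C=C/C4=CCOC4=O
F2 | step 3 | (8S)-8,17-epoxy aldehyde (8,17-epoxide of 5) | O1C[C@@]12CC[C@@H]3[C@](C)(COC(C)=O)[C@H](O)CC[C@@]3(C)[C@@H]2C=O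
F3 | step 3 | (8S)-8,17-epoxy alcohol (8,17-epoxide of 6) | O1C[C@@]12CC[C@@H]3[C@](C)(COC(C)=O)[C@H](O)CC[C@@]3(C)[C@@H]2CO
F4 | step 3 | 17-iodo-8-hydroxy iodohydrin from F3 | IC[C@]1(O)CC[C@@H]2[C@](C)(COC(C)=O)[C@H](O)CC[C@@]2(C)[C@@H]1CO
F5 | step 5 | 7-bromocoumarin (purchased) | O=c1ccc2ccc(Br)cc2o1
F6 | step 2 | 3,19-O-dibutylstannylene acetal of 2 | C=C1CC[C@@H]2[C@](C)(CO[Sn](CCCC)(CCCC)O3)[C@H]3CC[C@@]2(C)[C@@H]1/C=C/C4=CCOC4=O
F7 | step 4 | 3,19-O-isopropylidene derivative of 2 | C=C1CC[C@@H]2[C@](C)(COC(C)(C)O3)[C@H]3CC[C@@]2(C)[C@@H]1/C=C/C4=CCOC4=O
F8 | step 4 | 11,12-diol of F7 (C11/C12 undefined, transient) | C=C1CC[C@@H]2[C@](C)(COC(C)(C)O3)[C@H]3CC[C@@]2(C)[C@@H]1C(O)C(O)C4=CCOC4=O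
F9 | step 4 | 3,19-O-isopropylidene C11 aldehyde | C=C1CC[C@@H]2[C@](C)(COC(C)(C)O3)[C@H]3CC[C@@]2(C)[C@@H]1C=O
F10 | step 4 | 3,19-O-isopropylidene C11 alcohol | C=C1CC[C@@H]2[C@](C)(COC(C)(C)O3)[C@H]3CC[C@@]2(C)[C@@H]1CO
F11 | step 4 | 3,19-O-isopropylidene umbelliferyl ether | C=C1CC[C@@H]2[C@](C)(COC(C)(C)O3)[C@H]3CC[C@@]2(C)[C@@H]1COc1ccc2ccc(=O)oc2c1
F12 | step 4 | 3,19-diol umbelliferyl ether (deacetyl target) | C=C1CC[C@@H]2[C@](C)(CO)[C@H](O)CC[C@@]2(C)[C@@H]1COc1ccc2ccc(=O)oc2c1
A1 | alternative 1 | 7-{[(2E,6E)-9-[(2R,3S)-3-(acetoxymethyl)-3-methyloxiran-2-yl]-3,7-dimethylnona-2,6-dien-1-yl]oxy}coumarin | CC(=O)OC[C@]1(C)O[C@@H]1CC/C(C)=C/CC/C(C)=C/COc1ccc2ccc(=O)oc2c1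
A2 | alternative 2 | (R)-Wieland–Miescher ketone | C[C@@]12CCC(=O)C=C1CCCC2=O
A3 | alternative 3 | 19-acetoxy-3-hydroxy-13,14,15,16-tetranorlabd-8(17)-en-12-oic acid (ent series) | C=C1CC[C@@H]2[C@](C)(COC(C)=O)[C@H](O)CC[C@@]2(C)[C@@H]1CC(=O)O
A4 | alternative 3 | N-hydroxyphthalimide ester of A3 | C=C1CC[C@@H]2[C@](C)(COC(C)=O)[C@H](O)CC[C@@]2(C)[C@@H]1CC(=O)ON1C(=O)c2ccccc2C1=O
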